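The runs were computed for an exercise; scatter was added.

A small charge of E carries this chemistry: E turns G into L, E binds L as X, Q frees J from X, and two E can pair into D.

| setting | dusk | midnight | flask |
|---|---|---|---|
| G | 0.13 M | 0.13 M | 0.13 M |
| Q | 1.1 equiv | 1.1 equiv | 1.10 equiv |
| E | 0.038 mol% | 0.086 mol% | 0.057 mol% |
| remark | run made earlier | run made earlier |  |

| run | time / min | J / % | G / % |
|---|---|---|---|
| dusk | 0.200 | 0 | 96.4 |
| dusk | 0.500 | 1.8 | 92.9 |
| dusk | 1.00 | 3.1 | 91.5 |
| dusk | 1.50 | 3.8 | 87.8 |
| dusk | 2.00 | 4.1 | 84.7 |
| dusk | 3.00 | 10.0 | 79.5 |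
| dusk | 4.00 | 12.3 | 75.7 |
| midnight | 0.500 | 3.1 | 89.7 |
| midnight | 1.00 | 7.1 | 84.5 |
| midnight | 1.50 | 11.0 | 77.4 |
| midnight | 2.00 | 14.1 | 74.2 |
| midnight | 2.50 | 17.0 | 70.2 |
| midnight | 3.00 | 18.5 | 67.6 |
| midnight | 4.00 | 23.2 | 63.0 |

(each reading ± 1 percentage point)

- the numbers in the tables scatter with a standard deviation of 1 percentage point
- steps that have been proposed: G + E -> E + L; E + L <-> X; Q + X -> E + J; 2 Q -> Z; 2 E <-> D

- factor on the rate of making J when 5.0% of the G are converted if E is charged twice over
- factor on the rate when 5.0% of the G are converted if E is charged at 0.6 mol% instead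

I follow the rate alone. After 4.00 min, the dusk run has made 12.3% of J and the midnight run 23.2%. That is a factor of 1.89 in J for a factor of 2.26 in E, so J grows less than the charge. I freeze the exponent that joins these factors, 0.777, the apparent order in E. It is a reading, and each J scatters by 1 percentage point. The midnight run has also gone further by then, with G at 63.0% against 75.7% at dusk, and I leave that inside the number.

With this order, each doubling of E loses a factor of 1.17 against strict proportion. From 0.057 mol%, a doubling therefore gives 1.71. Going to 0.6 mol% raises E by a factor of 10.5, and the loss accumulates to 1.69, so I commit to 6.23. This assumes the order read at 4.00 min also holds at 5.0% conversion and across the whole range of loadings.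

The forecast differs from my reckoning: it gives 1.95 and 9, on the ground that the runs “overlay on a normalised time axis”.

The flask gives 1.73 and 5.14.

    G + E → E + L (k = 93.6 /M/s)
    E + L ⇌ X (K = 660 /M, k = 914 /M/s)
    Q + X → E + J (k = 25.3 /M/s)
    2 Q → Z (k = 0.0239 /M/s)
    2 E ⇌ D, settled at all times (K = 13000 /M)

My frozen 0.777 gives a doubling of 1.71, close to 1.73, but its 6.23 lies above 5.14, and the flask's factor over that span corresponds to an exponent of 0.695. The largest single effect on the order is the binding of two E into D: in the flask at 0.057 mol% the order at 5.0% conversion is 0.84, and without that binding it is 1.0. D holds 24.7% of the catalyst in this flask after 0.300 min, with G at 94.9%, and at 0.6 mol%, at 5.0% conversion, it holds 64.8%.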